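Take what is left over first. Each turn of the enzyme spends one starting material and one second substrate, so 0.0500 M of starting material stays behind once the second substrate has gone. Second substrate is therefore the limiting reagent.

    starting material + free enzyme ⇌ first complex (K1 = 170 L mol⁻¹, k1 = 21600 L mol⁻¹ min⁻¹)
    first complex → loaded enzyme + first product (k2 = 284 min⁻¹)
    second substrate + loaded enzyme ⇌ second complex (K3 = 32.4 L mol⁻¹, k3 = 1.90 × 10⁵ L mol⁻¹ min⁻¹)
    second complex → free enzyme + target (k4 = 679 min⁻¹)
    target + first product → side product (k5 = 2.17 L mol⁻¹ min⁻¹)

| flask | starting material | second substrate | free enzyme | time | remark |
|---|---|---|---|---|---|
| zeta | 0.10 M (fed, over 8.0 min) | 0.0500 M | 50 µM | 10 min | all else is in the flask from the start; the feed brings no volume worth counting |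
| beta | 0.10 M | 0.0500 M (fed, over 8.0 min) | 50 µM | 10 min | all else is in the flask from the start; the feed brings no volume worth counting |
| alpha | 0.10 M | 0.0500 M | 50 µM | 10 min | everything together at the start |

1. which flask leads in amount of side product, in percent of the starting material charged ("all alike" within 1.5 percentage points) (zeta / beta / alpha / all alike)
2. how much side product is there at the end, in percent of the starting material charged: zeta
3. how much side product is there at the end, in percent of the starting material charged: beta
4. how much side product is there at the end, in percent of the starting material charged: alpha

How long is one turn? Adding the two binding steps, with their fall-backs, and the two chemical steps at full charges gives 0.00668 min. So 50 µM of enzyme makes target at 0.00749 M min⁻¹.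

Against what rate? Target and first product appear together and are lost together, so they stand equal. At 0.0500 M each, the side step runs at 0.00543 M min⁻¹, slower than turnover.

Then the side step can be ignored? No. That comparison holds for one moment, and it drifts. The side rate grows with the square of the target, from nothing at the start.

How long does making last? At the full-charge turn, alpha's second substrate lasts 6.68 min, inside the run. That is an estimate, not an end, since the turn lengthens as the charges fall. A linear rise squared averages a third of full strength.

On that estimate alpha gets 5.55 min: that is its exposure time, the minutes of full-strength side step a flask has had, counting the time after making plus a third of the making time. Multiplied by the rate constant and the charge, it gives 0.602. Equal partners lost by a second-order step then give up the share y/(1+y). For alpha that is 18.8%.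

And the feeds? Beta cannot finish before its feed ends, so its making time is at least 8.0 min and its exposure at most 4.67 min, and I commit to a share below 16.8%. For zeta I take starting material at half its charge, which lengthens the turn and gives an exposure of 5.10 min. So I put zeta below 17.8%. My leader is alpha.

The forecast also names alpha, with zeta 12%, beta 9.5% and alpha 16%, on these grounds: “All together at the start builds them up fastest and so gives the most side product”. My alpha figure stands above its value.

The simulation gives alpha as leader, with zeta 11.9%, beta 9.45% and alpha 16.1%.

Alpha's reading lies below my figure, and at 10.0 min alpha still held 1.63% of its second substrate. The exposure time carries to the alpha flask left until 25 min. Its exposure, reckoned with the same full-charge making time, is 20.5 min, which gives 2.23 and a side share of 34.5%. That flask read 16.1% target and 50.0% starting material, with side product at 33.9%.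

The constants are assumed; the result is computed.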